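**Plan**
- Retrosynthetic cuts: the lactone bonds O–C15 and C16–C13 are cut together, leaving CO2 and a propargylic bromide (C13≡C14–C15H2Br). The alkyne and C15 go back to a methyl ketone, the C8 hydroxymethyl to an exocyclic C8=C17 alkene. C4–C5 and C9–C10 are cut together to open both rings to an acyclic α-methyl β-keto ester diene, and C1–C2 is cut to an allylic bromide (from (E)-geranylacetone) plus an acetoacetate dianion.
- Forward order: the chain is joined at C1–C2; rings A and B close in one oxidative radical cascade (ring A first, then ring B); C3/C19 are reduced; C8 is hydroborated and epimerised; the ketone becomes the propargylic bromide; the butenolide ring is made last.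
- Enabling feature: in the butenolide ring (O, C15, C14, C13, C16) the unit O–C16(=O) is CO2 and C13–C14–C15 is a propargyl/allenyl anion. Carboxylation at C13 gives a 2-substituted buta-2,3-dienoic acid whose terminal C14=C15 bond takes the carboxyl oxygen at C15.
- Stereochemistry: absolute configuration from the 8-phenylmenthyl ester in the cyclisation; C5, C9 and C10 from the two E-alkenes through a chair–chair transition state; C4 from the axial preference of the ester; C3 by axial hydride delivery; C8 by thermodynamic epimerisation of the C17 aldehyde.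

Key step: step 16

Remarks on the chemistry
- Labdane numbering is used for the bicyclic compounds: C1–C10 trans-decalin (C5/C10 fusion), C11–C12 the CH2CH2 tether on C9, C13–C16 the side-chain terminus/butenolide, C17 on C8, C18 (CH3) and C19 (oxygenated carbon) on C4, C20 the CH3 on C10. "D" stands for the tris-TBS decalinyl group (1R,2S,4aS,5R,6R,8aS)-6-(TBSO)-2,5-bis(TBSOCH2)-5,8a-dimethyldecahydronaphthalen-1-yl.
- Assumption: the (1S,2R,5S)-8-phenylmenthyl ester is taken to shield the face of the C4 radical that leads to the (4S,5S,9R,10S) series drawn; if the sense of induction is the opposite, the antipodal auxiliary is used and nothing else changes.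
- Assumption: (E)-geranylacetone is used as the single 5E isomer.

**Step 1**
Reactants: 1 (E)-geranylacetone
Product: 2 2-[(3E)-4,8-dimethylnona-3,7-dien-1-yl]-2-methyl-1,3-dioxolane
Conditions: HOCH2CH2OH (3 equiv), PPTS (5 mol %), benzene, reflux, Dean–Stark
Reagents that add atoms: ethylene glycol OCCO
Why: Acid-catalysed ketalisation with azeotropic removal of water masks the methyl ketone against the later enolate, hydride and borane steps, and PPTS is too weak an acid to cyclise the 1,5-diene.

**Step 2**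
Reactants: 2 dioxolane of geranylacetone
Product: 3 (2E,6E)-2,6-dimethyl-9-(2-methyl-1,3-dioxolan-2-yl)nona-2,6-dien-1-ol
Conditions: SeO2 (0.3 equiv), t-BuOOH (2 equiv), salicylic acid (10 mol %), CH2Cl2, 0 → 25 °C
Reagents that add atoms: tert-butyl hydroperoxide CC(C)(C)OO
Why: Sharpless–Umbreit allylic oxidation (ene reaction then [2,3]-sigmatropic shift) should attack the more nucleophilic terminal isopropylidene group at its (E)-methyl, which gives the (E)-allylic alcohol.

**Step 3**
Reactants: 3 allylic alcohol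
Product: 4 2-[(3E,7E)-9-bromo-4,8-dimethylnona-3,7-dien-1-yl]-2-methyl-1,3-dioxolane
Conditions: CBr4 (1.2 equiv), PPh3 (1.2 equiv), CH2Cl2, 0 °C
Reagents that add atoms: carbon tetrabromide BrC(Br)(Br)Br
Why: Appel bromination converts the primary allylic alcohol into the bromide under neutral conditions, without allylic transposition or loss of the ketal.

**Step 4**
Reactants: 5 ethyl 2-methyl-3-oxobutanoate; 6 (1S,2R,5S)-8-phenylmenthol
Product: 7 (1S,2R,5S)-8-phenylmenthyl 2-methyl-3-oxobutanoate
Conditions: DMAP (20 mol %), toluene, reflux, EtOH distilled off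
Reagents that add atoms: none
Why: DMAP-catalysed transesterification of a β-keto ester (through the acylketene) attaches the auxiliary and is driven by removal of ethanol.

**Step 5**
Reactants: 7 auxiliary β-keto ester; 4 allylic bromide
Product: 9 (1S,2R,5S)-8-phenylmenthyl (6E,10E)-2,6,10-trimethyl-13-(2-methyl-1,3-dioxolan-2-yl)-3-oxotrideca-6,10-dienoate, via dianion 8 (not isolated)
Conditions: NaH (1.1 equiv), THF, 0 °C; n-BuLi (1.05 equiv), 0 °C; then 4, 0 → 25 °C; aq. NH4Cl
Reagents that add atoms: none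
Why: Weiler dianion alkylation: the more basic γ-carbanion of the acetoacetate dianion displaces the primary allylic bromide (SN2) and builds the C1–C2 bond while the α-methyl β-keto ester is kept.

**Step 6**
Reactants: 9 acyclic β-keto ester
Product: 10 (1S,2R,5S)-8-phenylmenthyl (4S,5S,9R,10S)-keto ester: trans-decalin with C3 ketone; C4 equatorial CH3 and axial CO2R syn to the C10 CH3; C8 exocyclic CH2; C9 equatorial 2-(2-methyl-1,3-dioxolan-2-yl)ethyl
Conditions: Mn(OAc)3·2H2O (2.2 equiv), Cu(OAc)2·H2O (0.2 equiv), degassed EtOH, 25 °C; minor diastereomer removed by chromatography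
Reagents that add atoms: none
Why: Snider-type oxidative radical polyene cyclisation: the trivalent manganese enolate gives the C4 α-keto ester radical, which closes rings A and B 6-endo/6-endo through a chair–chair transition state (trans-fusion and equatorial C9 chain from the E-alkenes, ester axial as in podocarpate syntheses), divalent copper oxidises the tertiary C8 radical to the exocyclic alkene, and the phenyl group of the auxiliary blocks one face of the radical and so sets the absolute configuration.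

**Step 7**
Reactants: 10 bicyclic keto ester
Product: 11 (3R,4R,5S,9R,10S)-diol: equatorial 3-OH; C4 axial CH2OH (C19) and equatorial CH3; C8 exocyclic CH2; C9 chain as in 10
Conditions: LiAlH4 (4 equiv), THF, 0 °C → reflux; H2O, 15% NaOH, H2O
Reagents that add atoms: none
Why: LiAlH4 should reduce the C3 ketone by axial hydride delivery on the face opposite the axial C4 ester (equatorial 3-OH) and then cleave the hindered ester to the C19 alcohol with release of the auxiliary.

**Step 8**
Reactants: 11 diol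
Product: 12 3,19-acetonide of 11 (2,2-dimethyl-1,3-dioxane across O3 and O19)
Conditions: 2-methoxypropene (3 equiv), PPTS (5 mol %), CH2Cl2, 0 → 25 °C
Reagents that add atoms: 2-methoxypropene COC(C)=C
Why: Acid-catalysed acetal formation closes the six-membered acetonide on the cis-disposed equatorial 3-OH and axial C19 hydroxymethyl (the 1,3-dioxane familiar from andrographolide) and leaves the dioxolane alone because no acetone or water is present.

**Step 9**
Reactants: 12 acetonide alkene
Product: 14 (8R)-17-alcohol: 12 with the C8 methylene replaced by H and an axial CH2OH, via borane 13 (not isolated)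
Conditions: 9-BBN (2.5 equiv), THF, 65 °C; then 3 M NaOH, 30% H2O2, 0 → 25 °C
Reagents that add atoms: hydrogen peroxide OO
Why: Anti-Markovnikov hydroboration–oxidation in which 9-BBN should approach the exocyclic alkene from the face opposite the axial C10 methyl, so that the new CH2OH is expected axial (8R), the C8 epimer that step 11 corrects.

**Step 10**
Reactants: 14 (8R)-17-alcohol
Product: 15 (8R)-17-aldehyde (axial CHO)
Conditions: TEMPO (10 mol %), PhI(OAc)2 (1.2 equiv), CH2Cl2, 25 °C
Reagents that add atoms: none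
Why: Oxoammonium (TEMPO) oxidation of the primary alcohol stops at the aldehyde under nearly neutral conditions that keep both acetals.

**Step 11**
Reactants: 15 axial aldehyde
Product: 17 (8S)-17-alcohol (equatorial CH2OH, trans to the C9 chain), via equatorial aldehyde 16 (not isolated)
Conditions: K2CO3 (0.5 equiv), MeOH, 25 °C; then NaBH4 (1.5 equiv), 0 °C
Reagents that add atoms: none
Why: Enolisation should equilibrate the axial aldehyde (1,3-diaxial to the C10 methyl) to the equatorial epimer, trans-diequatorial with the C9 chain, and reduction in the same flask fixes the 8S centre.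

**Step 12**
Reactants: 17 acetonide ketal alcohol
Product: 18 4-[(1R,2S,4aS,5R,6R,8aS)-6-hydroxy-2,5-bis(hydroxymethyl)-5,8a-dimethyldecahydronaphthalen-1-yl]butan-2-one
Conditions: 2 M aq. HCl, THF, 40 °C
Reagents that add atoms: water O
Why: Aqueous acid hydrolyses the acetonide and the dioxolane together, and no stereocentre is epimerisable under these conditions.

**Step 13**
Reactants: 18 triol ketone
Product: 19 4-D-butan-2-one (tris-TBS ether of 18)
Conditions: TBSOTf (4 equiv), 2,6-lutidine (6 equiv), CH2Cl2, −78 → 0 °C; aq. citric acid wash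
Reagents that add atoms: tert-butyldimethylsilyl triflate CC(C)(C)[Si](C)(C)OS(=O)(=O)C(F)(F)F
Why: The silyl triflate silylates all three hydroxyls, including the hindered C3 one, while the weak base leaves the methyl ketone (any silyl enol ether is hydrolysed in the acidic wash).

**Step 14**
Reactants: 19 tris-TBS methyl ketone
Product: 22 5-D-pent-2-yn-1-ol, via enol phosphate 20 (not isolated), via lithium acetylide 21 (not isolated)
Conditions: LDA (1.1 equiv), THF, −78 °C; ClP(O)(OEt)2 (1.2 equiv), −78 → 25 °C; LDA (2.4 equiv), −78 → 25 °C; (CH2O)n (5 equiv), 0 → 25 °C; aq. NH4Cl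
Reagents that add atoms: formaldehyde (from paraformaldehyde) C=O
Why: Negishi alkyne synthesis: kinetic deprotonation at the methyl group, O-phosphorylation, and LDA-induced E2 loss of diethyl phosphate followed by deprotonation give the lithium acetylide, which adds to formaldehyde to install C15.

**Step 15**
Reactants: 22 propargylic alcohol
Product: 23 1-bromo-5-D-pent-2-yne
Conditions: CBr4 (1.3 equiv), PPh3 (1.3 equiv), 2,6-lutidine (0.2 equiv), CH2Cl2, 0 °C
Reagents that add atoms: carbon tetrabromide BrC(Br)(Br)Br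
Why: Appel bromination proceeds by SN2 at the primary propargylic carbon (no allenyl bromide) under buffered conditions that the silyl ethers tolerate.

**Step 16**
Reactants: 23 propargylic bromide
Product: 26 3-(2-D-ethyl)furan-2(5H)-one, via propargylic Grignard reagent 24 (not isolated), via allenoic acid 25 (not isolated)
Conditions: Mg (Rieke, 1.3 equiv), THF, −78 °C; CO2 (dry, 1 atm), −78 → 0 °C; then AcOH (1.5 equiv), MeOH, CuCl (10 mol %), 55 °C
Reagents that add atoms: carbon dioxide O=C=O
Why: Magnesium inserts into the C15–Br bond to give the 2-alkynyl Grignard reagent 24, which attacks CO2 at its γ-carbon C13 through a cyclic SE2' transition state (Mg on the primary C15 and bound to a CO2 oxygen), so that the C16–C13 bond forms with propargyl-to-allenyl transposition; after protonation CuCl (monovalent copper) activates the terminal C14=C15 bond of the 2,3-allenoic acid 25, the carboxyl oxygen adds to C15 and protodemetalation at C14 leaves the conjugated C13=C14 bond. The closest known reaction types are the carbonation of 2-alkynyl Grignard reagents to 2-substituted buta-2,3-dienoic acids and the CuCl-catalysed cycloisomerisation of 2,3-allenoic acids to butenolides. The lactone ring (O, C15, C14, C13, C16) closes in the 5-endo mode onto the allene terminus, the only unstrained option because 4-exo attack at the central C14 would give a β-lactone. No stereocentre is created, and the six existing ones, all in the silyl-protected decalin, are not touched. The step needs γ- over α-carboxylation (attack through C15 would give the isomeric 3-alkynoic acid), and the γ-alkyl group secures it by holding the metal on the unhindered CH2 terminus so that CO2 is delivered to C13; Wurtz coupling is limited by forming the reagent at −78 °C from highly reactive magnesium.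

**Step 17**
Reactants: 26 tris-TBS butenolide
Product: 27 14-deoxy-17-hydroxyandrographolide
Conditions: HF·pyridine, pyridine, THF, 0 → 25 °C
Reagents that add atoms: none
Why: Fluoride cleaves the three silyl ethers (strong Si–F bond) under mildly acidic conditions to which the butenolide and the triol are stable.

**Compound list**
1 | (5E)-6,10-dimethylundeca-5,9-dien-2-one ((E)-geranylacetone) | CC(=O)CC/C=C(\C)CCC=C(C)C | starting material
2 | 2-[(3E)-4,8-dimethylnona-3,7-dien-1-yl]-2-methyl-1,3-dioxolane | CC1(CC/C=C(\C)CCC=C(C)C)OCCO1 | intermediate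
3 | (2E,6E)-2,6-dimethyl-9-(2-methyl-1,3-dioxolan-2-yl)nona-2,6-dien-1-ol | CC1(CC/C=C(\C)CC/C=C(\C)CO)OCCO1 | intermediate
4 | 2-[(3E,7E)-9-bromo-4,8-dimethylnona-3,7-dien-1-yl]-2-methyl-1,3-dioxolane | CC1(CC/C=C(\C)CC/C=C(\C)CBr)OCCO1 | intermediate
5 | ethyl 2-methyl-3-oxobutanoate | CCOC(=O)C(C)C(C)=O | starting material
6 | (1S,2R,5S)-5-methyl-2-(2-phenylpropan-2-yl)cyclohexan-1-ol ((+)-8-phenylmenthol) | O[C@H]1C[C@@H](C)CC[C@@H]1C(C)(C)c1ccccc1 | starting material
7 | (1S,2R,5S)-5-methyl-2-(2-phenylpropan-2-yl)cyclohexyl 2-methyl-3-oxobutanoate (C2 epimers) | CC(=O)C(C)C(=O)O[C@H]1C[C@@H](C)CC[C@@H]1C(C)(C)c1ccccc1 | intermediate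
8 | sodium lithium dienolate (dianion) of 7 | [Na+].[Li+].C=C([O-])C(C)=C([O-])O[C@H]1C[C@@H](C)CC[C@@H]1C(C)(C)c1ccccc1 | intermediate
9 | (1S,2R,5S)-8-phenylmenthyl (6E,10E)-2,6,10-trimethyl-13-(2-methyl-1,3-dioxolan-2-yl)-3-oxotrideca-6,10-dienoate (C2 epimers) | CC1(CC/C=C(\C)CC/C=C(\C)CCC(=O)C(C)C(=O)O[C@H]2C[C@@H](C)CC[C@@H]2C(C)(C)c2ccccc2)OCCO1 | intermediate
10 | (1S,2R,5S)-8-phenylmenthyl (1S,4aS,5R,8aS)-1,4a-dimethyl-6-methylidene-5-[2-(2-methyl-1,3-dioxolan-2-yl)ethyl]-2-oxodecahydronaphthalene-1-carboxylate (labdane numbering 4S,5S,9R,10S; ester axial) | C[C@]1(C(=O)O[C@H]2C[C@@H](C)CC[C@@H]2C(C)(C)c2ccccc2)[C@H]2CCC(=C)[C@@H](CCC3(C)OCCO3)[C@]2(C)CCC1=O | intermediate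
11 | (1R,2R,4aS,5R,8aS)-1-(hydroxymethyl)-1,4a-dimethyl-6-methylidene-5-[2-(2-methyl-1,3-dioxolan-2-yl)ethyl]decahydronaphthalen-2-ol (labdane numbering 3R,4R,5S,9R,10S) | C[C@]1(CO)[C@H]2CCC(=C)[C@@H](CCC3(C)OCCO3)[C@]2(C)CC[C@H]1O | intermediate
12 | 3,19-O-isopropylidene derivative (acetonide) of 11 | C[C@]1(COC(C)(C)O4)[C@H]2CCC(=C)[C@@H](CCC3(C)OCCO3)[C@]2(C)CC[C@H]14 | intermediate
13 | B-alkyl-9-borabicyclo[3.3.1]nonane from 12 (boron on C17; 8R, C17 axial) | C[C@]1(COC(C)(C)O4)[C@H]2CC[C@@H](CB5C6CCCC5CCC6)[C@@H](CCC3(C)OCCO3)[C@]2(C)CC[C@H]14 | intermediate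
14 | (8R)-17-alcohol: acetonide ketal with axial C8 CH2OH (3R,4R,5S,8R,9R,10S) | C[C@]1(COC(C)(C)O4)[C@H]2CC[C@@H](CO)[C@@H](CCC3(C)OCCO3)[C@]2(C)CC[C@H]14 | intermediate
15 | (8R)-17-aldehyde: axial C8 CHO (3R,4R,5S,8R,9R,10S) | C[C@]1(COC(C)(C)O4)[C@H]2CC[C@@H](C=O)[C@@H](CCC3(C)OCCO3)[C@]2(C)CC[C@H]14 | intermediate
16 | (8S)-17-aldehyde: equatorial C8 CHO (3R,4R,5S,8S,9R,10S) | C[C@]1(COC(C)(C)O4)[C@H]2CC[C@H](C=O)[C@@H](CCC3(C)OCCO3)[C@]2(C)CC[C@H]14 | intermediate
17 | (8S)-17-alcohol: equatorial C8 CH2OH (3R,4R,5S,8S,9R,10S) | C[C@]1(COC(C)(C)O4)[C@H]2CC[C@H](CO)[C@@H](CCC3(C)OCCO3)[C@]2(C)CC[C@H]14 | intermediate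
18 | 4-[(1R,2S,4aS,5R,6R,8aS)-6-hydroxy-2,5-bis(hydroxymethyl)-5,8a-dimethyldecahydronaphthalen-1-yl]butan-2-one | C[C@]1(CO)[C@H]2CC[C@H](CO)[C@@H](CCC(C)=O)[C@]2(C)CC[C@H]1O | intermediate
19 | 4-D-butan-2-one (tris-TBS ether of 18) | C[C@]1(CO[Si](C)(C)C(C)(C)C)[C@H]2CC[C@H](CO[Si](C)(C)C(C)(C)C)[C@@H](CCC(C)=O)[C@]2(C)CC[C@H]1O[Si](C)(C)C(C)(C)C | intermediate
20 | diethyl 4-D-but-1-en-2-yl phosphate | C[C@]1(CO[Si](C)(C)C(C)(C)C)[C@H]2CC[C@H](CO[Si](C)(C)C(C)(C)C)[C@@H](CCC(=C)OP(=O)(OCC)OCC)[C@]2(C)CC[C@H]1O[Si](C)(C)C(C)(C)C | intermediate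
21 | (4-D-but-1-yn-1-yl)lithium | C[C@]1(CO[Si](C)(C)C(C)(C)C)[C@H]2CC[C@H](CO[Si](C)(C)C(C)(C)C)[C@@H](CCC#C[Li])[C@]2(C)CC[C@H]1O[Si](C)(C)C(C)(C)C | intermediate
22 | 5-D-pent-2-yn-1-ol | C[C@]1(CO[Si](C)(C)C(C)(C)C)[C@H]2CC[C@H](CO[Si](C)(C)C(C)(C)C)[C@@H](CCC#CCO)[C@]2(C)CC[C@H]1O[Si](C)(C)C(C)(C)C | intermediate
23 | 1-bromo-5-D-pent-2-yne | C[C@]1(CO[Si](C)(C)C(C)(C)C)[C@H]2CC[C@H](CO[Si](C)(C)C(C)(C)C)[C@@H](CCC#CCBr)[C@]2(C)CC[C@H]1O[Si](C)(C)C(C)(C)C | intermediate
24 | (5-D-pent-2-yn-1-yl)magnesium bromide (in equilibrium with its allenyl form) | C[C@]1(CO[Si](C)(C)C(C)(C)C)[C@H]2CC[C@H](CO[Si](C)(C)C(C)(C)C)[C@@H](CCC#CC[Mg]Br)[C@]2(C)CC[C@H]1O[Si](C)(C)C(C)(C)C | intermediate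
25 | 2-(2-D-ethyl)buta-2,3-dienoic acid | C[C@]1(CO[Si](C)(C)C(C)(C)C)[C@H]2CC[C@H](CO[Si](C)(C)C(C)(C)C)[C@@H](CCC(=C=C)C(=O)O)[C@]2(C)CC[C@H]1O[Si](C)(C)C(C)(C)C | intermediate
26 | 3-(2-D-ethyl)furan-2(5H)-one | C[C@]1(CO[Si](C)(C)C(C)(C)C)[C@H]2CC[C@H](CO[Si](C)(C)C(C)(C)C)[C@@H](CCC3=CCOC3=O)[C@]2(C)CC[C@H]1O[Si](C)(C)C(C)(C)C | intermediate
27 | 3-{2-[(1R,2S,4aS,5R,6R,8aS)-6-hydroxy-2,5-bis(hydroxymethyl)-5,8a-dimethyldecahydronaphthalen-1-yl]ethyl}furan-2(5H)-one (14-deoxy-17-hydroxyandrographolide) | C[C@]1(CO)[C@H]2CC[C@H](CO)[C@@H](CCC3=CCOC3=O)[C@]2(C)CC[C@H]1O | target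

**Count**
Total steps: 17. Longest linear sequence: 16 steps (steps 1–3 and 5–17; step 4 is a one-step branch).

**Steps most likely to fail, with fallbacks**

Step 16. What may go wrong: carboxylation through the α-carbon C15 instead of C13 (leading to the isomeric 3-alkynoic acid and its enol lactone), Wurtz-type homocoupling while the Grignard reagent forms, and partial loss of silyl groups in warm acidic methanol (harmless, since step 17 removes them). The fallback sets out from 22 and comes back at 26. Trans-hydroalumination of the propargylic alcohol with NaAlH2(OCH2CH2OMe)2 in THF at 0 °C and iodinolysis at −78 °C should give the (Z)-3-iodo allylic alcohol F1 (iodine on C13, cis to C15H2OH). Carbonylative lactonisation of F1 (CO 1 atm, PdCl2(PPh3)2 5 mol %, K2CO3, THF, 50 °C) then closes the same butenolide 26, with C16 from CO and the ring oxygen from the C15 hydroxyl.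

Step 6. What may go wrong: poor or reversed facial discrimination by the auxiliary, oxidation of the intermediate C10 radical after only one ring has closed, and solvolysis of the dioxolane. The fallback sets out from 4 and comes back at 11; it secures the absolute configuration by resolution instead of by an auxiliary. The dianion of the achiral ester 5 (NaH, then n-BuLi) is alkylated with 4 to give the ethyl β-keto ester F2. The same Mn(OAc)3/Cu(OAc)2 cyclisation gives the racemic bicyclic ethyl keto ester F3, and LiAlH4 reduction gives the racemic diol F4. F4 is resolved by preparative chromatography on a chiral stationary phase to deliver 11.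

Step 2. What may go wrong: competing oxidation at the internal trisubstituted alkene, over-oxidation to the enal and incomplete conversion. The fallback sets out from 2 and comes back at 3; it degrades and rebuilds the chain terminus instead of oxidising a C–H bond. NBS in aqueous THF at 0 °C should give the terminal bromohydrin F5, and K2CO3 in MeOH the terminal epoxide F6. H5IO6 in THF/Et2O at 0 °C cleaves F6 to the aldehyde F7. Wittig reaction with Ph3P=C(CH3)CO2Et in toluene at 80 °C gives the (E)-enoate F8, and DIBAL-H in CH2Cl2 at −78 °C reduces F8 to 3.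

**Further compounds**
F1 | step 16 | (2Z)-5-D-3-iodopent-2-en-1-ol | C[C@]1(CO[Si](C)(C)C(C)(C)C)[C@H]2CC[C@H](CO[Si](C)(C)C(C)(C)C)[C@@H](CC/C(I)=C/CO)[C@]2(C)CC[C@H]1O[Si](C)(C)C(C)(C)C
F2 | step 6 | ethyl (6E,10E)-2,6,10-trimethyl-13-(2-methyl-1,3-dioxolan-2-yl)-3-oxotrideca-6,10-dienoate | CC1(CC/C=C(\C)CC/C=C(\C)CCC(=O)C(C)C(=O)OCC)OCCO1
F3 | step 6 | racemic ethyl 1,4a-dimethyl-6-methylidene-5-[2-(2-methyl-1,3-dioxolan-2-yl)ethyl]-2-oxodecahydronaphthalene-1-carboxylate (relative configuration of 10; both enantiomers) | C[C@]1(C(=O)OCC)[C@H]2CCC(=C)[C@@H](CCC3(C)OCCO3)[C@]2(C)CCC1=O.C[C@@]1(C(=O)OCC)[C@@H]2CCC(=C)[C@H](CCC3(C)OCCO3)[C@@]2(C)CCC1=O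
F4 | step 6 | racemic diol (11 and its enantiomer) | C[C@]1(CO)[C@H]2CCC(=C)[C@@H](CCC3(C)OCCO3)[C@]2(C)CC[C@H]1O.C[C@@]1(CO)[C@@H]2CCC(=C)[C@H](CCC3(C)OCCO3)[C@@]2(C)CC[C@@H]1O
F5 | step 2 | 2-[(3E)-7-bromo-8-hydroxy-4,8-dimethylnon-3-en-1-yl]-2-methyl-1,3-dioxolane (racemic) | CC1(CC/C=C(\C)CCC(Br)C(C)(C)O)OCCO1
F6 | step 2 | 2-[(3E)-6-(3,3-dimethyloxiran-2-yl)-4-methylhex-3-en-1-yl]-2-methyl-1,3-dioxolane (racemic) | CC1(CC/C=C(\C)CCC2OC2(C)C)OCCO1
F7 | step 2 | (4E)-4-methyl-7-(2-methyl-1,3-dioxolan-2-yl)hept-4-enal | CC1(CC/C=C(\C)CCC=O)OCCO1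
F8 | step 2 | ethyl (2E,6E)-2,6-dimethyl-9-(2-methyl-1,3-dioxolan-2-yl)nona-2,6-dienoate | CC1(CC/C=C(\C)CC/C=C(\C)C(=O)OCC)OCCO1
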